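## The problem

The target is the 7‑angelate 9‑tiglate of a longipin‑2‑en‑1‑one diol. Longipinane locants are used throughout: C1 is the ketone, C2=C3 the enone double bond with the methyl on C3, C4 and C11 the bridgeheads, C5 the ring‑A methine, C6 the gem‑dimethyl carbon, C7 the angelate carbinol, C8 the methylene, C9 the tiglate carbinol and C10 the quaternary methyl‑bearing carbon. Ring A is the cyclobutane C4–C5–C11–C10; the enone bridge C1–C2–C3 spans C11 and C4 on one face of it (ring B), and the four‑carbon bridge C9–C8–C7–C6 spans C10 and C5 on the other face (ring C, seven‑membered). Four of the six stereocentres (C4, C5, C10, C11) lie on ring A: in the closed tricycle they lock each other, but in a bicyclic precursor C5 and C10 can each carry their chain on the wrong face, and the bare bicyclo[3.1.1]heptane is chiral only because the carbonyl lies next to C11 and not C4. C9 is neopentylic beside quaternary C10 and needs reagent control, whereas C7 can be set from C9 through their 1,3‑anti relationship. The angelate isomerises to the tiglate under nucleophilic or basic catalysis, ring C as a β‑hydroxy or β‑acyloxy ketone can cleave or eliminate, and allylic cations beside the cyclobutane rearrange as pinene derivatives do. The enabling feature is that C8 and C7 are neighbours in ring C, flanked by the C9 carbinol and quaternary C6, so the C7–C8 bond can be made as the double bond of a cyclic silyl enol ether between two arms that C10 and C5 hold on the same face of ring A.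

## Retrosynthesis

**Angelate last.** The C7–O acyl bond of 32 is cut first, giving hydroxy tiglate 29 and angelic acid 30. The opposite order would drag the Z‑ester through a reduction and a second acylation. The forward step must acylate a neopentylic hydroxyl without a nucleophilic catalyst.

**Tiglate and C7 together.** The C7–H bond and the tiglate C–O bond of 29 are cut in one operation, back to β‑hydroxy ketone 26 and tiglaldehyde 27. Separate reduction and acylation would have to tell two neopentylic hydroxyls apart; the hemiacetal hydride transfer places the ester on C9 and the new hydroxyl on C7, anti to C9. 26 has one stereocentre and one ester less, and the forward reaction needs the C9 hydroxyl free.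

**Masked carbonyls.** 26 is traced through dihydroxy ketone 25 to the silylated tricycle 24, with the C1 carbonyl stored as a silyl‑protected allylic alcohol and C7 as its silyl enol ether. A free enone would not survive the borohydride, Grignard, borane and methyllithium steps and would compete when the methyl ketone is enolised. The forward steps are a global desilylation and an allylic oxidation that leaves C9 alone.

**Ring C.** 24 is opened at the C7=C8 double bond to diene 23, which has a vinyl group on the C9 carbinol and a 2‑silyloxypropenyl group on C6. Cutting C8–C9 (aldol) would leave C9 to substrate control, and cutting C5–C6 or C9–C10 would make a bond to a quaternary carbon during ring closure. 23 is bicyclic, and the forward reaction must join a terminal alkene to a hindered 1,1‑disubstituted enol ether.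

**The two arms.** The silyl ether and enol ether of 23 come from hydroxy ketone 22, the methyl ketone from the nitrile of 20, and the C9 carbinol of 20 from vinyl ketone 19. 19 comes from aldehyde 16 and vinylmagnesium bromide 17 through the epimeric alcohols 18. Direct addition to 16 would rest on an unknown facial bias, so C9 is set on 19 by a catalyst; the nitrile is kept until then because a methyl ketone would also be reduced.

**The C10 methyl.** 16 comes from ester 14 through alcohol 15, and 14 from the unmethylated bicyclic ester 13. If the methyl were present before ring A closes, the larger enolate unit would take the open side of C10 and push the methyl toward the C5 arm. Alkylating the finished bicycle reverses this, because the electrophile enters on the open side.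

**Ring A.** 13 is opened at C10–C11 to cyclohexenyl acetate 12, with the enolate carbon on C4 and a tosylate on C11. Cycloaddition routes to the four‑membered ring leave a carbonyl at C5; an intramolecular alkylation sets C11 by inversion. The forward reaction is a four‑membered closure that must beat O‑alkylation.

**C4–C10 by rearrangement.** 12 is cut at C4–C10 as a [3,3] shift, giving allylic alcohol 9 and trimethyl orthoacetate 10 by way of ketene acetal 11. The new bond must be cis to the bulky C5 substituent; conjugate addition or enolate alkylation would give trans, whereas a suprafacial shift copies the C2–O configuration onto C4 and moves the double bond to C2=C3. The forward step needs the C2 hydroxyl free and the C1 hydroxyl masked.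

**C5–C6 by epoxide opening.** 9 comes from hydroxy nitrile 5 through 6 (methyl for bromine), tosylate 7 and diol 8. 5 is cut at C5–C6 into vinyl epoxide 3 and isobutyronitrile 4. The tertiary nitrile anion forms the hindered bond, sets C5 and leaves the C11 oxygen trans to it, where the leaving group is needed; the nitrile is the future methyl ketone.

**Chiral pool.** 3 comes from acetonide 2 and this from bromodiol 1. 1 supplies C1–C5 and C11 with the two oxygens on one face in one enantiomeric form; the bromine steers the epoxidation and is later exchanged for the C3 methyl. The face of these oxygens becomes the face of C10, so the handedness of 1 fixes the absolute configuration of 32.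

## Roads not taken

**Alternative 1:** Cut C4–C5 and C10–C11 together. Triethylamine would dehydrochlorinate acid chloride A1 to a vinylketene, which adds across the trisubstituted alkene in a crossed [2+2] cycloaddition to give cyclobutanone A2.
- Merits: rings A and B form in one step from an open chain, C10 follows from the alkene geometry, and the bicycle is reached in fewer steps than the nine needed here.
- Weak points: facial selectivity hangs on a methyl‑bearing sp3 centre at C3 that must later be erased by moving the double bond and oxidising C1. C5 emerges as a carbonyl, so the bond to quaternary C6 and the C5–H configuration remain to be made.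
- Comparison: the chosen plan is longer to the bicycle, but sets C5 by SN2 opening of an epoxide and never has to deoxygenate a crowded cyclobutane carbon.

**Alternative 2:** Cut C5–C11, closing ring A last. N‑Benzyloxy‑N‑pivaloyloxy‑4‑(trifluoromethyl)benzamide would convert the bridging secondary amine A3 into an isodiazene that loses N2, and the 1,4‑diradical would recombine to the bis‑silyl ether A4.
- Merits: the strained ring is made last, rings B and C are assembled in an unstrained pyrrolidine frame, silyl ethers are tolerated, and no hindered enol‑ether metathesis is needed.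
- Weak points: the diradical is stabilised at C11 by the ketone and can fragment instead of closing a bicyclo[3.1.1]heptane inside a tricycle. Preparing A3 with both carbinols is at least as long as the present route.
- Comparison: ring C is closed more conventionally there. The chosen plan builds ring A by polar, stereospecific steps and leaves only ring C to a catalytic step that cannot fragment the skeleton.

**Alternative 3:** Cut C5–C6 in ring C. BF3·OEt2 would activate the cyclobutanone of A5, and its tetrasubstituted trimethylsilyl enol ether would add to give the tricyclic β‑hydroxy ketone A6.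
- Merits: loss of cyclobutanone strain drives the addition, the bond to quaternary C6 forms intramolecularly, and the C7 ketone is delivered directly. This aldol is arguably more dependable than metathesis of a hindered enol ether and reaches the tricycle sooner.
- Weak points: A6 has a tertiary hydroxyl at C5 that the target lacks. Removing it from a cyclobutanol that is also a β‑hydroxy ketone, with hydrogen delivered from the ring‑B face, adds risky steps; ring B still needs oxidation at C1.
- Comparison: the chosen plan has no superfluous oxygen and fixes C5 early and stereospecifically.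

Key step: step 18

Remarks on the chemistry:
- 1 is taken as the commercially supplied product of microbial cis‑dihydroxylation of bromobenzene.
- "Top" is the face of the six‑membered ring that carries the two oxygens of 1; C10 is later bonded on this face.
- In the oxazaborolidine reduction the quaternary C10 is assumed to act as the large group.

## Route

Step 1
Reactants: 1 (1S,2S)-3-bromocyclohexa-3,5-diene-1,2-diol
Product: 2 (3aS,7aS)-4-bromo-2,2-dimethyl-3a,7a-dihydro-1,3-benzodioxole
Conditions: Me2C(OMe)2, TsOH·H2O (cat.), acetone, 0 °C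
Reagents that add atoms: 2,2-dimethoxypropane, COC(C)(C)OC
Why: Acid-catalysed acetonide formation on the cis-diol; the dioxolane masks both hydroxyls and shields the top face of the diene.

Step 2
Reactants: 2 (3aS,7aS)-4-bromo-2,2-dimethyl-3a,7a-dihydro-1,3-benzodioxole
Product: 3 (3aS,7aS)-4-bromo-6,7-epoxy-2,2-dimethyl-3a,6,7,7a-tetrahydro-1,3-benzodioxole (oxirane anti to the dioxolane)
Conditions: mCPBA, CH2Cl2, 0 °C to rt
Reagents that add atoms: 3-chloroperoxybenzoic acid, OOC(=O)c1cccc(Cl)c1
Why: Prilezhaev epoxidation; the peracid should take the more electron-rich unbrominated C5=C11 double bond from the face opposite the dioxolane, the usual behaviour of this diene.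

Step 3
Reactants: 3 (3aS,7aS)-4-bromo-6,7-epoxy-2,2-dimethyl-3a,6,7,7a-tetrahydro-1,3-benzodioxole; 4 isobutyronitrile
Product: 5 2-(7-bromo-4-hydroxy-2,2-dimethyl-3a,4,5,7a-tetrahydro-1,3-benzodioxol-5-yl)-2-methylpropanenitrile
Conditions: 4, LiN(i-Pr)2, THF, −78 °C; then 3, −78 to 0 °C
Reagents that add atoms: none
Why: SN2 opening of the vinyl oxirane by a tertiary nitrile anion at the allylic carbon C5, anti to the oxirane oxygen; this sets C5 with the cyanoisopropyl group on the top face and leaves the C11 hydroxyl on the bottom face. Allylic activation and distance from the dioxolane should direct attack to C5 rather than C11.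

Step 4
Reactants: 5 2-(7-bromo-4-hydroxy-2,2-dimethyl-3a,4,5,7a-tetrahydro-1,3-benzodioxol-5-yl)-2-methylpropanenitrile
Product: 6 2-(4-hydroxy-2,2,7-trimethyl-3a,4,5,7a-tetrahydro-1,3-benzodioxol-5-yl)-2-methylpropanenitrile
Conditions: (MeBO)3, Pd(dppf)Cl2 (5 mol%), K2CO3, dioxane/H2O, 90 °C
Reagents that add atoms: trimethylboroxine, CB1OB(C)OB(C)O1
Why: Suzuki–Miyaura methylation of the alkenyl bromide; the C3 methyl is installed only after the bromine has steered the epoxidation and the oxirane has been consumed.

Step 5
Reactants: 6 2-(4-hydroxy-2,2,7-trimethyl-3a,4,5,7a-tetrahydro-1,3-benzodioxol-5-yl)-2-methylpropanenitrile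
Product: 7 5-(2-cyanopropan-2-yl)-2,2,7-trimethyl-3a,4,5,7a-tetrahydro-1,3-benzodioxol-4-yl 4-methylbenzenesulfonate
Conditions: TsCl, Et3N, Me3N·HCl (cat.), CH2Cl2, 0 °C to rt
Reagents that add atoms: 4-toluenesulfonyl chloride, Cc1ccc(cc1)S(Cl)(=O)=O
Why: Sulfonylation turns the C11 hydroxyl, trans to the C5 substituent, into the leaving group for the later inversion. A tosylate is chosen over a mesylate because it has no acidic α-hydrogens toward the amide bases used later.

Step 6
Reactants: 7 5-(2-cyanopropan-2-yl)-2,2,7-trimethyl-3a,4,5,7a-tetrahydro-1,3-benzodioxol-4-yl 4-methylbenzenesulfonate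
Product: 8 6-(2-cyanopropan-2-yl)-2,3-dihydroxy-4-methylcyclohex-4-en-1-yl 4-methylbenzenesulfonate
Conditions: CF3CO2H/H2O/THF, 0 °C to rt
Reagents that add atoms: none
Why: Acid hydrolysis of the acetonide; the nitrile is inert and the tosylate, deactivated toward ionisation by its β-oxygen, should survive.

Step 7
Reactants: 8 6-(2-cyanopropan-2-yl)-2,3-dihydroxy-4-methylcyclohex-4-en-1-yl 4-methylbenzenesulfonate
Product: 9 2-(tert-butyldimethylsilyloxy)-6-(2-cyanopropan-2-yl)-3-hydroxy-4-methylcyclohex-4-en-1-yl 4-methylbenzenesulfonate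
Conditions: t-BuMe2SiCl (1.05 equiv), imidazole, DMF, −20 to 0 °C
Reagents that add atoms: tert-butyldimethylsilyl chloride, CC(C)(C)[Si](C)(C)Cl
Why: Selective silylation; the equatorial, non-allylic C1 hydroxyl should react before the pseudo-axial allylic C2 hydroxyl, which is flanked by the methyl-bearing sp2 carbon, as is usual for the distal hydroxyl of such cyclohexene cis-diols.

Step 8
Reactants: 9 2-(tert-butyldimethylsilyloxy)-6-(2-cyanopropan-2-yl)-3-hydroxy-4-methylcyclohex-4-en-1-yl 4-methylbenzenesulfonate; 10 trimethyl orthoacetate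
Product: 12 methyl 2-[4-(tert-butyldimethylsilyloxy)-6-(2-cyanopropan-2-yl)-2-methyl-5-(tosyloxy)cyclohex-2-en-1-yl]acetate, via ketene acetal 11 (not isolated)
Conditions: 10 (excess), EtCO2H (cat.), xylene, 135 °C, MeOH distilled off
Reagents that add atoms: none
Why: Johnson–Claisen rearrangement; orthoester exchange at the allylic hydroxyl and loss of methanol give 11, whose suprafacial [3,3] shift delivers the acetate carbon to C4 on the top face, cis to the C5 substituent. The double bond moves to C2=C3, where the enone needs it.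

Step 9
Reactants: 12 methyl 2-[4-(tert-butyldimethylsilyloxy)-6-(2-cyanopropan-2-yl)-2-methyl-5-(tosyloxy)cyclohex-2-en-1-yl]acetate
Product: 13 methyl 4-(tert-butyldimethylsilyloxy)-7-(2-cyanopropan-2-yl)-2-methylbicyclo[3.1.1]hept-2-ene-6-carboxylate (C10 epimers)
Conditions: LiN(SiMe3)2, THF, −78 to 40 °C, high dilution
Reagents that add atoms: none
Why: Intramolecular enolate alkylation (4-exo-tet), the reaction type of cyclobutane- and bicyclobutane-carboxylate closures; the ester enolate on the pseudo-axial C4 chain displaces the equatorial C11 tosylate from the top face with inversion, so both C10 bonds end cis to the C5 substituent. E2 loss of the tosylate is disfavoured because both β-hydrogens are syn to it, and a lithium enolate in THF favours C- over O-alkylation; the C10 configuration is erased in step 10.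

Step 10
Reactants: 13 methyl 4-(tert-butyldimethylsilyloxy)-7-(2-cyanopropan-2-yl)-2-methylbicyclo[3.1.1]hept-2-ene-6-carboxylate (C10 epimers)
Product: 14 methyl 4-(tert-butyldimethylsilyloxy)-7-(2-cyanopropan-2-yl)-2,6-dimethylbicyclo[3.1.1]hept-2-ene-6-carboxylate
Conditions: LiN(i-Pr)2, THF/DMPU, −78 to −30 °C; then MeI
Reagents that add atoms: iodomethane, CI
Why: Ester enolate alkylation; iodomethane should attack the exocyclic enolate at C10 from the ring-B face, because the other face lies against the 1,3-related cyanoisopropyl group on C5. The methyl then ends syn to ring B and the ester on the side of the C5 arm, which completes ring A.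

Step 11
Reactants: 14 methyl 4-(tert-butyldimethylsilyloxy)-7-(2-cyanopropan-2-yl)-2,6-dimethylbicyclo[3.1.1]hept-2-ene-6-carboxylate
Product: 15 2-[4-(tert-butyldimethylsilyloxy)-6-(hydroxymethyl)-2,6-dimethylbicyclo[3.1.1]hept-2-en-7-yl]-2-methylpropanenitrile
Conditions: LiBH4, MeOH (1 equiv), THF, 0 to 50 °C
Reagents that add atoms: none
Why: Chemoselective borohydride reduction; LiBH4 reduces the ester to the primary alcohol and leaves the tertiary nitrile and the alkene untouched.

Step 12
Reactants: 15 2-[4-(tert-butyldimethylsilyloxy)-6-(hydroxymethyl)-2,6-dimethylbicyclo[3.1.1]hept-2-en-7-yl]-2-methylpropanenitrile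
Product: 16 2-[4-(tert-butyldimethylsilyloxy)-6-formyl-2,6-dimethylbicyclo[3.1.1]hept-2-en-7-yl]-2-methylpropanenitrile
Conditions: Dess–Martin periodinane, NaHCO3, CH2Cl2, 0 °C to rt
Reagents that add atoms: none
Why: Dess–Martin oxidation of a neopentylic primary alcohol to an aldehyde that cannot enolise.

Step 13
Reactants: 16 2-[4-(tert-butyldimethylsilyloxy)-6-formyl-2,6-dimethylbicyclo[3.1.1]hept-2-en-7-yl]-2-methylpropanenitrile; 17 vinylmagnesium bromide
Product: 18 2-[4-(tert-butyldimethylsilyloxy)-6-(1-hydroxyprop-2-enyl)-2,6-dimethylbicyclo[3.1.1]hept-2-en-7-yl]-2-methylpropanenitrile (C9 epimers)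
Conditions: 17, THF, −78 to −20 °C
Reagents that add atoms: none
Why: Grignard addition; the aldehyde is far more reactive than the hindered tertiary nitrile at low temperature. No facial selectivity is relied on, since C9 is reset in steps 14 and 15.

Step 14
Reactants: 18 2-[4-(tert-butyldimethylsilyloxy)-6-(1-hydroxyprop-2-enyl)-2,6-dimethylbicyclo[3.1.1]hept-2-en-7-yl]-2-methylpropanenitrile (C9 epimers)
Product: 19 2-[6-acryloyl-4-(tert-butyldimethylsilyloxy)-2,6-dimethylbicyclo[3.1.1]hept-2-en-7-yl]-2-methylpropanenitrile
Conditions: Dess–Martin periodinane, NaHCO3, CH2Cl2, 0 °C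
Reagents that add atoms: none
Why: Dess–Martin oxidation of the allylic alcohols converges both epimers on one vinyl ketone under neutral conditions.

Step 15
Reactants: 19 2-[6-acryloyl-4-(tert-butyldimethylsilyloxy)-2,6-dimethylbicyclo[3.1.1]hept-2-en-7-yl]-2-methylpropanenitrile
Product: 20 2-[4-(tert-butyldimethylsilyloxy)-6-[(1R)-1-hydroxyprop-2-enyl]-2,6-dimethylbicyclo[3.1.1]hept-2-en-7-yl]-2-methylpropanenitrile
Conditions: (S)-Me-CBS oxazaborolidine [(S)-1-methyl-3,3-diphenyltetrahydro-1H,3H-pyrrolo[1,2-c][1,3,2]oxazaborole, 0.5 equiv], catecholborane, toluene, −78 °C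
Reagents that add atoms: none
Why: Corey–Bakshi–Shibata reduction; with quaternary C10 as the large and vinyl as the small group the (S)-catalyst should give the (R)-carbinol at C9. Catecholborane does not hydroborate the ring alkene at this temperature and the nitrile is inert.

Step 16
Reactants: 20 2-[4-(tert-butyldimethylsilyloxy)-6-[(1R)-1-hydroxyprop-2-enyl]-2,6-dimethylbicyclo[3.1.1]hept-2-en-7-yl]-2-methylpropanenitrile
Product: 22 3-[4-(tert-butyldimethylsilyloxy)-6-[(1R)-1-hydroxyprop-2-enyl]-2,6-dimethylbicyclo[3.1.1]hept-2-en-7-yl]-3-methylbutan-2-one, via ketimine 21 (not isolated)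
Conditions: MeLi (4 equiv), Et2O, 0 °C to rt; then aq. AcOH/NaOAc, THF, rt
Reagents that add atoms: methyllithium, [Li]C; water, O
Why: Organolithium addition to a nitrile; the first equivalent deprotonates the hydroxyl, the N-lithio ketimine cannot add a second methyl, and buffered aqueous acid hydrolyses 21 to the methyl ketone. A seven-membered hemiketal of this hindered ketone is not expected to interfere.

Step 17
Reactants: 22 3-[4-(tert-butyldimethylsilyloxy)-6-[(1R)-1-hydroxyprop-2-enyl]-2,6-dimethylbicyclo[3.1.1]hept-2-en-7-yl]-3-methylbutan-2-one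
Product: 23 tert-butyldimethylsilyl ether of the bicyclic diene with a (1R)-1-(triethylsilyloxy)prop-2-enyl group on C10 and a 2-methyl-3-(triethylsilyloxy)but-3-en-2-yl group on C5
Conditions: Et3SiOTf (3 equiv), Et3N, CH2Cl2, −78 to 0 °C
Reagents that add atoms: triethylsilyl trifluoromethanesulfonate, CC[Si](CC)(CC)OS(=O)(=O)C(F)(F)F
Why: Silyl triflate and amine silylate the C9 hydroxyl and convert the methyl ketone into its silyl enol ether in one operation; the ketone can enolise only toward its methyl group because C6 is quaternary.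

Step 18
Reactants: 23 tert-butyldimethylsilyl ether of the bicyclic diene with a (1R)-1-(triethylsilyloxy)prop-2-enyl group on C10 and a 2-methyl-3-(triethylsilyloxy)but-3-en-2-yl group on C5
Product: 24 1-(tert-butyldimethylsilyloxy)-7,9-bis(triethylsilyloxy)longipina-2,7-diene
Conditions: (H2IMes)(PCy3)Cl2Ru=CHPh (second-generation Grubbs catalyst, 15 mol%), toluene (2 mM), 80 °C, argon purge
Reagents that add atoms: none
Why: Ring-closing metathesis onto a silyl enol ether: the benzylidene first exchanges with the monosubstituted C9 vinyl group, the only unhindered terminal alkene, to give the ruthenium alkylidene at the future C8. This carbene adds across the 1,1-disubstituted enol ether to a ruthenacyclobutane, and cycloreversion releases the C7=C8 double bond and a methylidene that carries the cycle on with loss of ethene. The closest known reaction type is ruthenium-catalysed ring-closing metathesis of terminal alkenes with silyl enol ethers to five- to seven-membered cyclic silyl enol ethers; a 2-silyloxypropenyl group beside a quaternary carbon is at the edge of that scope. Ring C closes as a seven-membered cycloalkene in the usual endocyclic mode, and the new trisubstituted double bond is not at a bridgehead. No stereocentre is formed or touched; C7 is fixed at the ketone level without any enolisation step. The step needs initiation at the vinyl group and closure faster than dimerisation: C10 and C5 hold the two arms 1,3-cis on ring A, the gem-dimethyl group restricts them further, and high dilution with an argon purge suppresses dimerisation and removes ethene. The trisubstituted ring-B alkene is a pinene-type double bond that ruthenium carbenes should not open, and the silyl ethers at C1 and C9 are inert.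

Step 19
Reactants: 24 1-(tert-butyldimethylsilyloxy)-7,9-bis(triethylsilyloxy)longipina-2,7-diene
Product: 25 (9R)-1,9-dihydroxylongipin-2-en-7-one
Conditions: HF·pyridine, pyridine, THF, 0 °C to rt
Reagents that add atoms: none
Why: Fluoride-mediated desilylation removes both triethylsilyl groups, which unmasks the C7 ketone, and the tert-butyldimethylsilyl ether at C1. Buffering with pyridine should avoid retro-aldol cleavage and ionisation of the allylic C1 alcohol.

Step 20
Reactants: 25 (9R)-1,9-dihydroxylongipin-2-en-7-one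
Product: 26 (9R)-9-hydroxylongipin-2-ene-1,7-dione
Conditions: MnO2 (activated, excess), CH2Cl2, rt
Reagents that add atoms: none
Why: MnO2 oxidises only the allylic C1 hydroxyl, as in the verbenol-to-verbenone change, and leaves the saturated C9 carbinol and the β-hydroxy ketone alone.

Step 21
Reactants: 26 (9R)-9-hydroxylongipin-2-ene-1,7-dione; 27 tiglaldehyde
Product: 29 (7R,9R)-7-hydroxy-9-tigloyloxylongipin-2-en-1-one, via hemiacetal 28 (not isolated)
Conditions: 27 (6 equiv), SmI2 (0.3 equiv), THF, −10 °C
Reagents that add atoms: none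
Why: Evans–Tishchenko reduction; the samarium alkoxide of the C9 hydroxyl adds to tiglaldehyde, and hemiacetal 28 passes its hydride through a six-membered chair to the C7 ketone on the face of the C9 oxygen. The new C7 hydroxyl is therefore 1,3-anti (trans on ring C) and C9 leaves as the tiglate; the ring-B enone is out of reach of this intramolecular transfer.

Step 22
Reactants: 29 (7R,9R)-7-hydroxy-9-tigloyloxylongipin-2-en-1-one; 30 angelic acid
Product: 32 (7R,9R)-7-angeloyloxy-9-tigloyloxylongipin-2-en-1-one (CNP0236543.4), via mixed anhydride 31 (not isolated)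
Conditions: 30, 2,4,6-Cl3C6H2COCl, Et3N, toluene, rt; then 29, toluene, 80 °C
Reagents that add atoms: 2,4,6-trichlorobenzoyl chloride, O=C(Cl)c1c(Cl)cc(Cl)cc1Cl (its atoms are carried only in 31)
Why: Yamaguchi-type mixed-anhydride esterification; the C7 hydroxyl attacks the unhindered angeloyl carbonyl of 31. No nucleophilic catalyst is used, so the Z-double bond should not isomerise, and the tiglate is untouched.

## Compound list

1 | (1S,2S)-3-bromocyclohexa-3,5-diene-1,2-diol | O[C@@H]1[C@H](O)C(Br)=CC=C1 | starting material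
2 | (3aS,7aS)-4-bromo-2,2-dimethyl-3a,7a-dihydro-1,3-benzodioxole | CC1(C)O[C@H]2C=CC=C(Br)[C@H]2O1 | intermediate
3 | (3aS,7aS)-4-bromo-6,7-epoxy-2,2-dimethyl-3a,6,7,7a-tetrahydro-1,3-benzodioxole, oxirane (C5–C11) anti to the dioxolane | CC1(C)O[C@H]2[C@@H]3O[C@@H]3C=C(Br)[C@H]2O1 | intermediate
4 | isobutyronitrile | CC(C)C#N | starting material
5 | 2-(7-bromo-4-hydroxy-2,2-dimethyl-3a,4,5,7a-tetrahydro-1,3-benzodioxol-5-yl)-2-methylpropanenitrile; cyanoisopropyl cis to the dioxolane, hydroxyl trans to both | CC1(C)O[C@H]2[C@H](O)[C@@H](C(C)(C)C#N)C=C(Br)[C@H]2O1 | intermediate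
6 | 2-(4-hydroxy-2,2,7-trimethyl-3a,4,5,7a-tetrahydro-1,3-benzodioxol-5-yl)-2-methylpropanenitrile, configuration as in 5 | CC1(C)O[C@H]2[C@H](O)[C@@H](C(C)(C)C#N)C=C(C)[C@H]2O1 | intermediate
7 | 5-(2-cyanopropan-2-yl)-2,2,7-trimethyl-3a,4,5,7a-tetrahydro-1,3-benzodioxol-4-yl 4-methylbenzenesulfonate | CC1(C)O[C@H]2[C@H](OS(=O)(=O)c3ccc(C)cc3)[C@@H](C(C)(C)C#N)C=C(C)[C@H]2O1 | intermediate
8 | 6-(2-cyanopropan-2-yl)-2,3-dihydroxy-4-methylcyclohex-4-en-1-yl 4-methylbenzenesulfonate; hydroxyls and cyanoisopropyl on the top face, tosyloxy on the bottom face | O[C@H]1[C@H](OS(=O)(=O)c2ccc(C)cc2)[C@@H](C(C)(C)C#N)C=C(C)[C@H]1O | intermediate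
9 | 2-(tert-butyldimethylsilyloxy)-6-(2-cyanopropan-2-yl)-3-hydroxy-4-methylcyclohex-4-en-1-yl 4-methylbenzenesulfonate (silyl on the C1 oxygen) | CC(C)(C)[Si](C)(C)O[C@H]1[C@H](OS(=O)(=O)c2ccc(C)cc2)[C@@H](C(C)(C)C#N)C=C(C)[C@H]1O | intermediate
10 | trimethyl orthoacetate | COC(C)(OC)OC | starting material
11 | ketene acetal: 3-O-(1-methoxyethenyl) derivative of 9 | CC(C)(C)[Si](C)(C)O[C@H]1[C@H](OS(=O)(=O)c2ccc(C)cc2)[C@@H](C(C)(C)C#N)C=C(C)[C@H]1OC(=C)OC | intermediate (not isolated)
12 | methyl 2-[4-(tert-butyldimethylsilyloxy)-6-(2-cyanopropan-2-yl)-2-methyl-5-(tosyloxy)cyclohex-2-en-1-yl]acetate; acetate, cyanoisopropyl and silyloxy on the top face, tosyloxy on the bottom face | CC(C)(C)[Si](C)(C)O[C@@H]1C=C(C)[C@H](CC(=O)OC)[C@H](C(C)(C)C#N)[C@H]1OS(=O)(=O)c2ccc(C)cc2 | intermediate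
13 | methyl 4-(tert-butyldimethylsilyloxy)-7-(2-cyanopropan-2-yl)-2-methylbicyclo[3.1.1]hept-2-ene-6-carboxylate; 7-substituent anti to the alkene bridge, silyloxy on the C6 side, both C6 (= C10) epimers | COC(=O)C1[C@@H]2[C@H](O[Si](C)(C)C(C)(C)C)C=C(C)[C@H]1[C@@H]2C(C)(C)C#N | intermediate
14 | methyl 4-(tert-butyldimethylsilyloxy)-7-(2-cyanopropan-2-yl)-2,6-dimethylbicyclo[3.1.1]hept-2-ene-6-carboxylate; 6-methyl syn to the alkene bridge, ester and 7-substituent anti to it and cis to each other | COC(=O)[C@@]1(C)[C@@H]2[C@H](O[Si](C)(C)C(C)(C)C)C=C(C)[C@H]1[C@@H]2C(C)(C)C#N | intermediate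
15 | 2-[4-(tert-butyldimethylsilyloxy)-6-(hydroxymethyl)-2,6-dimethylbicyclo[3.1.1]hept-2-en-7-yl]-2-methylpropanenitrile, configuration as in 14 | OC[C@@]1(C)[C@@H]2[C@H](O[Si](C)(C)C(C)(C)C)C=C(C)[C@H]1[C@@H]2C(C)(C)C#N | intermediate
16 | 2-[4-(tert-butyldimethylsilyloxy)-6-formyl-2,6-dimethylbicyclo[3.1.1]hept-2-en-7-yl]-2-methylpropanenitrile | O=C[C@@]1(C)[C@@H]2[C@H](O[Si](C)(C)C(C)(C)C)C=C(C)[C@H]1[C@@H]2C(C)(C)C#N | intermediate
17 | vinylmagnesium bromide | C=C[Mg]Br | starting material
18 | 2-[4-(tert-butyldimethylsilyloxy)-6-(1-hydroxyprop-2-enyl)-2,6-dimethylbicyclo[3.1.1]hept-2-en-7-yl]-2-methylpropanenitrile, both C9 epimers | C=CC(O)[C@@]1(C)[C@@H]2[C@H](O[Si](C)(C)C(C)(C)C)C=C(C)[C@H]1[C@@H]2C(C)(C)C#N | intermediate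
19 | 2-[6-acryloyl-4-(tert-butyldimethylsilyloxy)-2,6-dimethylbicyclo[3.1.1]hept-2-en-7-yl]-2-methylpropanenitrile | C=CC(=O)[C@@]1(C)[C@@H]2[C@H](O[Si](C)(C)C(C)(C)C)C=C(C)[C@H]1[C@@H]2C(C)(C)C#N | intermediate
20 | 2-[4-(tert-butyldimethylsilyloxy)-6-[(1R)-1-hydroxyprop-2-enyl]-2,6-dimethylbicyclo[3.1.1]hept-2-en-7-yl]-2-methylpropanenitrile | C=C[C@@H](O)[C@@]1(C)[C@@H]2[C@H](O[Si](C)(C)C(C)(C)C)C=C(C)[C@H]1[C@@H]2C(C)(C)C#N | intermediate
21 | ketimine: 7-(3-imino-2-methylbutan-2-yl) analogue of 20 | C=C[C@@H](O)[C@@]1(C)[C@@H]2[C@H](O[Si](C)(C)C(C)(C)C)C=C(C)[C@H]1[C@@H]2C(C)(C)C(C)=N | intermediate (not isolated)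
22 | 3-[4-(tert-butyldimethylsilyloxy)-6-[(1R)-1-hydroxyprop-2-enyl]-2,6-dimethylbicyclo[3.1.1]hept-2-en-7-yl]-3-methylbutan-2-one | C=C[C@@H](O)[C@@]1(C)[C@@H]2[C@H](O[Si](C)(C)C(C)(C)C)C=C(C)[C@H]1[C@@H]2C(C)(C)C(C)=O | intermediate
23 | metathesis precursor: 4-(tert-butyldimethylsilyloxy)-2,6-dimethylbicyclo[3.1.1]hept-2-ene with 6-[(1R)-1-(triethylsilyloxy)prop-2-enyl] and 7-[2-methyl-3-(triethylsilyloxy)but-3-en-2-yl], both arms anti to the alkene bridge | C=C[C@@H](O[Si](CC)(CC)CC)[C@@]1(C)[C@@H]2[C@H](O[Si](C)(C)C(C)(C)C)C=C(C)[C@H]1[C@@H]2C(C)(C)C(=C)O[Si](CC)(CC)CC | intermediate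
24 | 1-(tert-butyldimethylsilyloxy)-7,9-bis(triethylsilyloxy)longipina-2,7-diene (tricyclic cyclic silyl enol ether) | CC[Si](CC)(CC)OC1=C[C@@H](O[Si](CC)(CC)CC)[C@@]2(C)[C@@H]3[C@H](O[Si](C)(C)C(C)(C)C)C=C(C)[C@H]2[C@@H]3C1(C)C | intermediate
25 | (9R)-1,9-dihydroxylongipin-2-en-7-one, C1 hydroxyl on the side of C10 | O=C1C[C@@H](O)[C@@]2(C)[C@@H]3[C@H](O)C=C(C)[C@H]2[C@@H]3C1(C)C | intermediate
26 | (9R)-9-hydroxylongipin-2-ene-1,7-dione | O=C1C[C@@H](O)[C@@]2(C)[C@@H]3C(=O)C=C(C)[C@H]2[C@@H]3C1(C)C | intermediate
27 | tiglaldehyde, (E)-2-methylbut-2-enal | C/C=C(\C)C=O | starting material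
28 | hemiacetal of 26 at the C9 oxygen with tiglaldehyde (samarium-bound, hemiacetal carbon undefined) | O=C1C[C@@H](OC(O)/C(C)=C/C)[C@@]2(C)[C@@H]3C(=O)C=C(C)[C@H]2[C@@H]3C1(C)C | intermediate (not isolated)
29 | (7R,9R)-7-hydroxy-9-tigloyloxylongipin-2-en-1-one | O[C@@H]1C[C@@H](OC(=O)/C(C)=C/C)[C@@]2(C)[C@@H]3C(=O)C=C(C)[C@H]2[C@@H]3C1(C)C | intermediate
30 | angelic acid, (Z)-2-methylbut-2-enoic acid | C/C=C(/C)C(=O)O | starting material
31 | angelic 2,4,6-trichlorobenzoic anhydride | C/C=C(/C)C(=O)OC(=O)c1c(Cl)cc(Cl)cc1Cl | intermediate (not isolated)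
32 | (7R,9R)-7-angeloyloxy-9-tigloyloxylongipin-2-en-1-one, CNP0236543.4 | C/C=C(/C)C(=O)O[C@@H]1C[C@@H](OC(=O)/C(C)=C/C)[C@@]2(C)[C@@H]3C(=O)C=C(C)[C@H]2[C@@H]3C1(C)C | target

## Step count and least certain steps

Total: 22 steps. Longest linear sequence: 22 steps, from 1 to 32; 4, 10, 17, 27 and 30 are commercial and enter directly.

**Step 18 (key step).** The ruthenium alkylidene may fail to engage the hindered 1,1-disubstituted enol ether, so that dimerisation through the vinyl group, double-bond migration or catalyst decay takes over.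
Fallback: close ring C by an aldol reaction at C8–C9 instead. Alcohol 15 is treated with methyllithium and hydrolysed to the hydroxy methyl ketone F1, and Dess–Martin oxidation gives keto aldehyde F2. The lithium enolate of the methyl ketone (LiN(i-Pr)2, THF, −78 °C; the aldehyde cannot enolise) adds intramolecularly to give the seven-membered β-hydroxy ketone F3. HF·pyridine returns the route to 25. This gives up catalyst control at C9, so C9 epimers may have to be separated.

**Step 9.** O-alkylation of the enolate, which would close an unstrained six-membered ketene acetal, or intermolecular Claisen condensation may outrun the four-membered C-alkylation.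
Fallback: use a malonate, which alkylates only on carbon. Alcohol 9 is acylated with methyl malonyl chloride to F4. Ireland–Claisen rearrangement (Et3N, Me3SiCl, heat), hydrolysis and (trimethylsilyl)diazomethane give dimethyl malonate F5. NaH in DMF closes the cyclobutane-1,1-diester F6, and Krapcho demethoxycarbonylation (LiCl, wet DMSO, 150 °C) returns to 13.

**Step 10.** Deprotonation may stall if the C10 hydrogen lies in the pocket beside the C5 arm; wrong-face methylation is the second risk.
Fallback: methylate at the aldehyde stage, where enolisation is easy and reversible. 13 is reduced with LiBH4 to alcohol F7 and oxidised with Dess–Martin periodinane to aldehyde F8. KOt-Bu and MeI in THF then methylate C10 under the same facial bias and return to 16.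

**Step 7.** Site selectivity between the two secondary hydroxyls of 8 may be poor.
Fallback: differentiate them through a cyclic orthoester. 8 and trimethyl orthoacetate (camphorsulfonic acid cat.) give orthoester F9, which mild aqueous acid opens to the pseudo-axial, allylic C2 acetate F10. Silylation of the C1 hydroxyl (t-BuMe2SiOTf, 2,6-lutidine, −78 °C) gives F11. Ireland–Claisen rearrangement (LiN(i-Pr)2, Me3SiCl, THF, −78 °C to rt) gives acid F12, and (trimethylsilyl)diazomethane returns to 12.

**Step 21.** The enal may be consumed by reductive coupling or conjugate reduction at samarium, or hemiacetal formation at the neopentylic C9 hydroxyl may be too slow for hydride transfer.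
Fallback: run the same reduction with acetaldehyde and exchange the ester. 26 with acetaldehyde and SmI2 gives the C9 acetate F13 with the anti C7 hydroxyl. Et3SiOTf and 2,6-lutidine protect C7 as F14, K2CO3 in MeOH at 0 °C removes the acetate to F15, and tiglic anhydride with DMAP gives F16. HF·pyridine returns to 29.

## Further compounds

F1 | step 18 | 3-[4-(tert-butyldimethylsilyloxy)-6-(hydroxymethyl)-2,6-dimethylbicyclo[3.1.1]hept-2-en-7-yl]-3-methylbutan-2-one | OC[C@@]1(C)[C@@H]2[C@H](O[Si](C)(C)C(C)(C)C)C=C(C)[C@H]1[C@@H]2C(C)(C)C(C)=O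
F2 | step 18 | 4-(tert-butyldimethylsilyloxy)-2,6-dimethyl-7-(2-methyl-3-oxobutan-2-yl)bicyclo[3.1.1]hept-2-ene-6-carbaldehyde | O=C[C@@]1(C)[C@@H]2[C@H](O[Si](C)(C)C(C)(C)C)C=C(C)[C@H]1[C@@H]2C(C)(C)C(C)=O
F3 | step 18 | (9R)-1-(tert-butyldimethylsilyloxy)-9-hydroxylongipin-2-en-7-one | O=C1C[C@@H](O)[C@@]2(C)[C@@H]3[C@H](O[Si](C)(C)C(C)(C)C)C=C(C)[C@H]2[C@@H]3C1(C)C
F4 | step 9 | methyl malonate mixed ester of 9 at the C2 oxygen | CC(C)(C)[Si](C)(C)O[C@H]1[C@H](OS(=O)(=O)c2ccc(C)cc2)[C@@H](C(C)(C)C#N)C=C(C)[C@H]1OC(=O)CC(=O)OC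
F5 | step 9 | dimethyl 2-[4-(tert-butyldimethylsilyloxy)-6-(2-cyanopropan-2-yl)-2-methyl-5-(tosyloxy)cyclohex-2-en-1-yl]malonate | CC(C)(C)[Si](C)(C)O[C@@H]1C=C(C)[C@H](C(C(=O)OC)C(=O)OC)[C@H](C(C)(C)C#N)[C@H]1OS(=O)(=O)c2ccc(C)cc2
F6 | step 9 | dimethyl 4-(tert-butyldimethylsilyloxy)-7-(2-cyanopropan-2-yl)-2-methylbicyclo[3.1.1]hept-2-ene-6,6-dicarboxylate | COC(=O)C1(C(=O)OC)[C@@H]2[C@H](O[Si](C)(C)C(C)(C)C)C=C(C)[C@H]1[C@@H]2C(C)(C)C#N
F7 | step 10 | 2-[4-(tert-butyldimethylsilyloxy)-6-(hydroxymethyl)-2-methylbicyclo[3.1.1]hept-2-en-7-yl]-2-methylpropanenitrile (C10 epimers) | OCC1[C@@H]2[C@H](O[Si](C)(C)C(C)(C)C)C=C(C)[C@H]1[C@@H]2C(C)(C)C#N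
F8 | step 10 | 2-[4-(tert-butyldimethylsilyloxy)-6-formyl-2-methylbicyclo[3.1.1]hept-2-en-7-yl]-2-methylpropanenitrile (C10 epimers) | O=CC1[C@@H]2[C@H](O[Si](C)(C)C(C)(C)C)C=C(C)[C@H]1[C@@H]2C(C)(C)C#N
F9 | step 7 | cyclic methyl orthoacetate of diol 8 (orthoester carbon undefined) | COC1(C)O[C@H]2[C@H](OS(=O)(=O)c3ccc(C)cc3)[C@@H](C(C)(C)C#N)C=C(C)[C@H]2O1
F10 | step 7 | C2 acetate of diol 8 with free C1 hydroxyl | O[C@H]1[C@H](OS(=O)(=O)c2ccc(C)cc2)[C@@H](C(C)(C)C#N)C=C(C)[C@H]1OC(C)=O
F11 | step 7 | C2 acetate C1 tert-butyldimethylsilyl ether of diol 8 | CC(C)(C)[Si](C)(C)O[C@H]1[C@H](OS(=O)(=O)c2ccc(C)cc2)[C@@H](C(C)(C)C#N)C=C(C)[C@H]1OC(C)=O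
F12 | step 7 | 2-[4-(tert-butyldimethylsilyloxy)-6-(2-cyanopropan-2-yl)-2-methyl-5-(tosyloxy)cyclohex-2-en-1-yl]acetic acid | CC(C)(C)[Si](C)(C)O[C@@H]1C=C(C)[C@H](CC(=O)O)[C@H](C(C)(C)C#N)[C@H]1OS(=O)(=O)c2ccc(C)cc2
F13 | step 21 | (7R,9R)-9-acetoxy-7-hydroxylongipin-2-en-1-one | O[C@@H]1C[C@@H](OC(C)=O)[C@@]2(C)[C@@H]3C(=O)C=C(C)[C@H]2[C@@H]3C1(C)C
F14 | step 21 | (7R,9R)-9-acetoxy-7-(triethylsilyloxy)longipin-2-en-1-one | CC[Si](CC)(CC)O[C@@H]1C[C@@H](OC(C)=O)[C@@]2(C)[C@@H]3C(=O)C=C(C)[C@H]2[C@@H]3C1(C)C
F15 | step 21 | (7R,9R)-9-hydroxy-7-(triethylsilyloxy)longipin-2-en-1-one | CC[Si](CC)(CC)O[C@@H]1C[C@@H](O)[C@@]2(C)[C@@H]3C(=O)C=C(C)[C@H]2[C@@H]3C1(C)C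
F16 | step 21 | (7R,9R)-9-tigloyloxy-7-(triethylsilyloxy)longipin-2-en-1-one | CC[Si](CC)(CC)O[C@@H]1C[C@@H](OC(=O)/C(C)=C/C)[C@@]2(C)[C@@H]3C(=O)C=C(C)[C@H]2[C@@H]3C1(C)C
A1 | alternative 1 | (3Z,6E)-8-(tert-butyldimethylsilyloxy)-5,7,11-trimethyl-10-oxododeca-3,6-dienoyl chloride | ClC(=O)C/C=C\[C@@H](C)/C=C(\C)[C@H](O[Si](C)(C)C(C)(C)C)CC(=O)C(C)C
A2 | alternative 1 | bicyclo[3.1.1]hept-2-en-6-one carrying the ring-C chain | CC(C)C(=O)C[C@@H](O[Si](C)(C)C(C)(C)C)[C@@]1(C)[C@@H]2C=C[C@@H](C)[C@H]1C2=O
A3 | alternative 2 | bridged secondary amine with NH between C5 and C11 | CC(C)(C)[Si](C)(C)O[C@@H]1C[C@@H](O[Si](CC)(CC)CC)[C@@]2(C)[C@@H]3C(=O)C=C(C)[C@H]2[C@@H](N3)C1(C)C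
A4 | alternative 2 | bis-silyl ether of the tricyclic enone diol | CC(C)(C)[Si](C)(C)O[C@@H]1C[C@@H](O[Si](CC)(CC)CC)[C@@]2(C)[C@@H]3C(=O)C=C(C)[C@H]2[C@@H]3C1(C)C
A5 | alternative 3 | bicyclo[3.1.1]hept-2-en-6-one with the trimethylsilyl enol ether of the side-chain isopropyl ketone | CC(C)=C(O[Si](C)(C)C)C[C@@H](O[Si](C)(C)C(C)(C)C)[C@@]1(C)[C@@H]2CC=C(C)[C@H]1C2=O
A6 | alternative 3 | tricyclic β-hydroxy ketone (tertiary cyclobutanol) | O=C1C[C@@H](O[Si](C)(C)C(C)(C)C)[C@@]2(C)[C@@H]3CC=C(C)[C@H]2[C@]3(O)C1(C)C
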